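## Retrosynthetic overview

1. Target 25 ⇒ alcohol 24 (oxidation at C10) ⇒ core aldehyde 14 + furan-bearing allyl chloride 22 (C9–C10 bond, α-selective allylbarium addition).
2. Core 14 ⇒ acyclic epoxy enal ester 10 in one cascade that mirrors the likely biogenesis: the ester carbonyl opens the 15,16-epoxide at C16 with inversion (γ-lactone first), then the freed C15 hydroxyl adds to C12 of the enal (oxa-Michael, THF ring second, C12 set by an amine catalyst).
3. 10 ⇒ diene ester 7 (Shi epoxidation sets C15 and C16; deacetylation; MnO2) ⇒ geranyl acetate 1 + trimethyl orthoacetate 4 (Schenck ene reaction, Johnson–Claisen rearrangement).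
4. 22 ⇒ 3-furanmethanol 15 + isoprene monoxide 18 (copper-catalysed SN2′ opening); the furan ring is bought in.

Assumption (atom labels used below): C10 = ketone carbon, C12 and C15 = the substituted THF carbons, C16 = lactone carbinol carbon, C19 = lactone carbonyl, C7=C8 = side-chain olefin; the target is (12R,15R,16S).

## Route

Step 1
Reactants: 1 geranyl acetate
Product: 3 (2E)-6-hydroxy-3,7-dimethylocta-2,7-dien-1-yl acetate (racemic), via allylic hydroperoxide 2 (not isolated)
Conditions: O2, visible light, tetraphenylporphyrin (0.5 mol%), CH2Cl2, 0 °C; then PPh3, 0 °C to rt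
Reagents that add atoms: dioxygen, O=O
Why: Schenck ene reaction: singlet oxygen attacks only the electron-rich 6,7-olefin (the 2,3-olefin is deactivated by the allylic acetate) and hydrogen abstraction from the (Z)-methyl group gives the secondary hydroperoxide with an isopropenyl group, which PPh3 reduces; the regioisomeric tertiary alcohol (about half of the material) is removed by chromatography and the racemic carbinol centre is destroyed in step 2.

Step 2
Reactants: 3 (2E)-6-hydroxy-3,7-dimethylocta-2,7-dien-1-yl acetate; 4 trimethyl orthoacetate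
Product: 7 methyl (4E,8E)-10-acetoxy-4,8-dimethyldeca-4,8-dienoate, via mixed orthoester 5 (not isolated), via ketene acetal 6 (not isolated)
Conditions: MeC(OMe)3 (5 equiv), EtCO2H (5 mol%), 110 °C, MeOH distilled off
Reagents that add atoms: none
Why: Johnson–Claisen orthoester rearrangement: the chair transition state with the chain equatorial gives the (4E)-trisubstituted olefin (above 95:5) and the two-carbon ester arm that becomes C18–C19, while the allylic acetate is a spectator.

Step 3
Reactants: 7 methyl (4E,8E)-10-acetoxy-4,8-dimethyldeca-4,8-dienoate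
Product: 8 methyl (4R,5R,8E)-10-acetoxy-4,5-epoxy-4,8-dimethyldec-8-enoate
Conditions: Shi ketone (1,2:4,5-di-O-isopropylidene-β-D-erythro-2,3-hexodiulo-2,6-pyranose, 30 mol%), Oxone (2KHSO5·KHSO4·K2SO4), K2CO3, Bu4NHSO4, MeCN/CH2(OMe)2–aq. Na2B4O7 (pH 10.5), 0 °C
Reagents that add atoms: potassium peroxymonosulfate (KHSO5, active part of Oxone), [K+].[O-]S(=O)(=O)OO
Why: Shi asymmetric epoxidation: the chiral dioxirane from the D-fructose-derived ketone attacks the electron-rich 4,5-olefin through the spiro transition state and gives the (4R,5R)-epoxide (the future C16 and C15), while the 8,9-olefin next to the acetate is too electron-poor to react.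

Step 4
Reactants: 8 methyl (4R,5R,8E)-10-acetoxy-4,5-epoxy-4,8-dimethyldec-8-enoate
Product: 9 methyl (4R,5R,8E)-4,5-epoxy-10-hydroxy-4,8-dimethyldec-8-enoate
Conditions: K2CO3 (0.2 equiv), MeOH, 0 °C
Reagents that add atoms: none
Why: Base-catalysed transesterification (methanolysis) removes the acetate; the methyl ester only exchanges with itself and the trisubstituted epoxide is inert to K2CO3/MeOH at 0 °C.

Step 5
Reactants: 9 methyl (4R,5R,8E)-4,5-epoxy-10-hydroxy-4,8-dimethyldec-8-enoate
Product: 10 methyl (4R,5R,8E)-4,5-epoxy-4,8-dimethyl-10-oxodec-8-enoate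
Conditions: MnO2 (activated, 15 equiv), CH2Cl2, rt
Reagents that add atoms: none
Why: MnO2 oxidation of the primary allylic alcohol gives the (E)-enal under neutral heterogeneous conditions that leave the epoxide and ester alone and do not isomerise the olefin.

Step 6
Reactants: 10 methyl (4R,5R,8E)-4,5-epoxy-4,8-dimethyl-10-oxodec-8-enoate
Product: 14 2-[(2R,5R)-2-methyl-5-[(2S)-2-methyl-5-oxotetrahydrofuran-2-yl]tetrahydrofuran-2-yl]acetaldehyde, via hydroxy lactone enal 11 (not isolated), via iminium ion 12 (not isolated), via cyclic enamine 13 (not isolated)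
Conditions: TsOH·H2O (10 mol%), H2O (1 equiv), CH2Cl2, 0 °C to rt; then (S)-α,α-diphenylprolinol trimethylsilyl ether (20 mol%), 0 °C to rt
Reagents that add atoms: water, O
Why: Proposed new method: the acid first activates the epoxide so that the ester carbonyl oxygen attacks the tertiary carbon C16 5-exo with inversion (the known acid-catalysed epoxy ester lactonisation, water converting the alkoxy-oxocarbenium ion into lactone and methanol), giving the γ-lactone with 16S and the free (15R)-hydroxyl; the amine, as its tosylate salt, then condenses with the (E)-enal to an iminium ion whose upper face is blocked by the diphenyl(silyloxy)methyl group, so the tethered hydroxyl closes 5-exo-trig on the open face of C12 to set 12R, and hydrolysis of the enamine returns the catalyst; the closest known reaction type is the diarylprolinol silyl ether-catalysed oxa-Michael addition to enals, including phenol additions to β,β-disubstituted terpenoid enals that create tetrasubstituted chromane carbons, whereas closure of an aliphatic hydroxyl onto a β,β-disubstituted enal under catalyst control is untested.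

Step 7
Reactants: 15 3-furanmethanol
Product: 17 3-(chloromethyl)furan, via chlorosulfite ester 16 (not isolated)
Conditions: SOCl2, pyridine, Et2O, 0 °C
Reagents that add atoms: thionyl chloride, ClS(Cl)=O
Why: Chlorination of the primary alcohol through its chlorosulfite (displacement by chloride), with pyridine taking up HCl so that the acid-sensitive furan survives.

Step 8
Reactants: 17 3-(chloromethyl)furan; 18 isoprene monoxide (2-methyl-2-vinyloxirane)
Product: 20 (2E)-5-(furan-3-yl)-2-methylpent-2-en-1-ol, via furylmethylmagnesium chloride 19 (not isolated)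
Conditions: Mg, THF, 0 °C (slow addition of 17); then CuBr·SMe2 (10 mol%), 18, −40 to 0 °C; aq. NH4Cl
Reagents that add atoms: none
Why: Copper-catalysed SN2′ (1,4-) opening of the vinyl oxirane by the furylmethyl Grignard reagent places the nucleophile on the vinyl terminus and gives the (E)-trisubstituted allylic alcohol (E:Z about 9:1, minor isomer removed), which fixes the C7=C8 geometry of the target.

Step 9
Reactants: 20 (2E)-5-(furan-3-yl)-2-methylpent-2-en-1-ol
Product: 22 3-[(3E)-5-chloro-4-methylpent-3-en-1-yl]furan, via allylic mesylate 21 (not isolated)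
Conditions: MsCl, 2,4,6-collidine, LiCl, DMF, 0 °C
Reagents that add atoms: lithium chloride (LiCl), [Li+].[Cl-]
Why: Collington–Meyers chlorination: the mesylate formed in situ is displaced by chloride in a direct SN2 reaction without allylic transposition or loss of (E)-geometry, and the buffered medium spares the furan.

Step 10
Reactants: 22 3-[(3E)-5-chloro-4-methylpent-3-en-1-yl]furan; 14 2-[(2R,5R)-2-methyl-5-[(2S)-2-methyl-5-oxotetrahydrofuran-2-yl]tetrahydrofuran-2-yl]acetaldehyde
Product: 24 (5S)-5-[(2R,5R)-5-[(4E)-7-(furan-3-yl)-2-hydroxy-4-methylhept-4-en-1-yl]-5-methyltetrahydrofuran-2-yl]-5-methyldihydrofuran-2(3H)-one (both carbinol epimers), via allylbarium chloride 23 (not isolated)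
Conditions: BaI2, Li, biphenyl, THF, rt (active barium); 22, −78 °C; then 14, −78 °C; aq. NH4Cl
Reagents that add atoms: none
Why: Yamamoto-type allylbarium addition: the allylbarium reagent made at −78 °C is configurationally stable and attacks the aldehyde through its α-carbon (α:γ above 9:1) with retention of the (E)-olefin, and it reacts with the aldehyde far faster than with the lactone; the new carbinol centre forms as a mixture that is erased in step 11.

Step 11
Reactants: 24 (5S)-5-[(2R,5R)-5-[(4E)-7-(furan-3-yl)-2-hydroxy-4-methylhept-4-en-1-yl]-5-methyltetrahydrofuran-2-yl]-5-methyldihydrofuran-2(3H)-one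
Product: 25 (5S)-5-[(2R,5R)-5-[(4E)-7-(furan-3-yl)-4-methyl-2-oxohept-4-en-1-yl]-5-methyltetrahydrofuran-2-yl]-5-methyldihydrofuran-2(3H)-one (target)
Conditions: Dess–Martin periodinane, pyridine, CH2Cl2, 0 °C to rt
Reagents that add atoms: none
Why: Dess–Martin oxidation under pyridine buffer converts the homoallylic alcohol into the β,γ-unsaturated ketone without moving the C7=C8 olefin into conjugation and without epimerising C12 by retro-oxa-Michael reaction.

## Compound list

1 | geranyl acetate [(2E)-3,7-dimethylocta-2,6-dien-1-yl acetate] | CC(C)=CCC/C(C)=C/COC(C)=O | starting material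
2 | (2E)-6-hydroperoxy-3,7-dimethylocta-2,7-dien-1-yl acetate (racemic) | C=C(C)C(OO)CC/C(C)=C/COC(C)=O | intermediate (not isolated)
3 | (2E)-6-hydroxy-3,7-dimethylocta-2,7-dien-1-yl acetate (racemic) | C=C(C)C(O)CC/C(C)=C/COC(C)=O | intermediate
4 | trimethyl orthoacetate | CC(OC)(OC)OC | starting material
5 | (2E)-6-(1,1-dimethoxyethoxy)-3,7-dimethylocta-2,7-dien-1-yl acetate (mixed orthoester) | C=C(C)C(CC/C(C)=C/COC(C)=O)OC(C)(OC)OC | intermediate (not isolated)
6 | (2E)-6-[(1-methoxyethenyl)oxy]-3,7-dimethylocta-2,7-dien-1-yl acetate (ketene acetal) | C=C(C)C(CC/C(C)=C/COC(C)=O)OC(=C)OC | intermediate (not isolated)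
7 | methyl (4E,8E)-10-acetoxy-4,8-dimethyldeca-4,8-dienoate | COC(=O)CC/C(C)=C/CC/C(C)=C/COC(C)=O | intermediate
8 | methyl (4R,5R,8E)-10-acetoxy-4,5-epoxy-4,8-dimethyldec-8-enoate | COC(=O)CC[C@@]1(C)O[C@@H]1CC/C(C)=C/COC(C)=O | intermediate
9 | methyl (4R,5R,8E)-4,5-epoxy-10-hydroxy-4,8-dimethyldec-8-enoate | COC(=O)CC[C@@]1(C)O[C@@H]1CC/C(C)=C/CO | intermediate
10 | methyl (4R,5R,8E)-4,5-epoxy-4,8-dimethyl-10-oxodec-8-enoate | COC(=O)CC[C@@]1(C)O[C@@H]1CC/C(C)=C/C=O | intermediate
11 | (5S)-5-[(1R,4E)-1-hydroxy-4-methyl-6-oxohex-4-en-1-yl]-5-methyldihydrofuran-2(3H)-one | O=C/C=C(C)/CC[C@H]([C@]1(C)CCC(=O)O1)O | intermediate (not isolated)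
12 | iminium tosylate formed from 11 and (S)-α,α-diphenylprolinol trimethylsilyl ether | C[Si](C)(C)OC(c1ccccc1)(c1ccccc1)[C@@H]1CCC[N+]1=C/C=C(C)/CC[C@H]([C@]2(C)CCC(=O)O2)O.Cc1ccc(cc1)S(=O)(=O)[O-] | intermediate (not isolated)
13 | enamine of 14 with (S)-α,α-diphenylprolinol trimethylsilyl ether (THF ring closed, 12R) | C[Si](C)(C)OC(c1ccccc1)(c1ccccc1)[C@@H]1CCCN1/C=C/[C@@]1(C)CC[C@H]([C@]2(C)CCC(=O)O2)O1 | intermediate (not isolated)
14 | 2-[(2R,5R)-2-methyl-5-[(2S)-2-methyl-5-oxotetrahydrofuran-2-yl]tetrahydrofuran-2-yl]acetaldehyde | O=CC[C@@]1(C)CC[C@H]([C@]2(C)CCC(=O)O2)O1 | intermediate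
15 | 3-furanmethanol | OCc1ccoc1 | starting material
16 | furan-3-ylmethyl chlorosulfite | ClS(=O)OCc1ccoc1 | intermediate (not isolated)
17 | 3-(chloromethyl)furan | ClCc1ccoc1 | intermediate
18 | isoprene monoxide (2-methyl-2-vinyloxirane, racemic) | CC1(C=C)CO1 | starting material
19 | (furan-3-ylmethyl)magnesium chloride | Cl[Mg]Cc1ccoc1 | intermediate (not isolated)
20 | (2E)-5-(furan-3-yl)-2-methylpent-2-en-1-ol | OC/C(C)=C/CCc1ccoc1 | intermediate
21 | (2E)-5-(furan-3-yl)-2-methylpent-2-en-1-yl methanesulfonate | CS(=O)(=O)OC/C(C)=C/CCc1ccoc1 | intermediate (not isolated)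
22 | 3-[(3E)-5-chloro-4-methylpent-3-en-1-yl]furan | ClC/C(C)=C/CCc1ccoc1 | intermediate
23 | [(2E)-5-(furan-3-yl)-2-methylpent-2-en-1-yl]barium chloride | Cl[Ba]C/C(C)=C/CCc1ccoc1 | intermediate (not isolated)
24 | (5S)-5-[(2R,5R)-5-[(4E)-7-(furan-3-yl)-2-hydroxy-4-methylhept-4-en-1-yl]-5-methyltetrahydrofuran-2-yl]-5-methyldihydrofuran-2(3H)-one (both carbinol epimers) | C/C(=C\CCc1ccoc1)CC(O)C[C@@]1(C)CC[C@H]([C@]2(C)CCC(=O)O2)O1 | intermediate
25 | (5S)-5-[(2R,5R)-5-[(4E)-7-(furan-3-yl)-4-methyl-2-oxohept-4-en-1-yl]-5-methyltetrahydrofuran-2-yl]-5-methyldihydrofuran-2(3H)-one | C/C(=C\CCc1ccoc1)CC(=O)C[C@@]1(C)CC[C@H]([C@]2(C)CCC(=O)O2)O1 | target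

## Step count and risks

Total step count: 11. Longest linear sequence: 8 steps (1 → 25 through steps 1–6, 10 and 11); the furan fragment takes steps 7–9.

**Most likely to fail, first: step 6.** Iminium formation from a β,β-disubstituted enal is slow. E/Z scrambling through the dienamine, or slow retro-oxa-Michael reaction of the product, could erode the C12 ratio. Facial control by the catalyst at a tetrasubstituted carbon with an aliphatic hydroxyl is unproven. The fallback sets out from 10 and comes back at 25: the fragments are joined first and the rings are closed last under thermodynamic control. Allylbarium chloride 23 is added to the enal of 10 at −78 °C (ester and epoxide untouched) to give methyl (4R,5R,8E,12E)-4,5-epoxy-15-(furan-3-yl)-10-hydroxy-4,8,12-trimethylpentadeca-8,12-dienoate F1. Dess–Martin oxidation gives methyl (4R,5R,8E,12E)-4,5-epoxy-15-(furan-3-yl)-4,8,12-trimethyl-10-oxopentadeca-8,12-dienoate F2. TsOH·H2O in wet CH2Cl2 then opens the epoxide through the ester carbonyl to the hydroxy lactone enone F3 (not isolated), which closes by reversible acid-catalysed oxa-Michael addition to 25 and its C12 epimer F4. The epimers are separated and the C12 epimer F4 is returned to the same acid, where it re-equilibrates through F3.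

**Second: step 10.** The α/γ ratio and (E)-retention of a β-methyl-substituted allylbarium reagent are not certain, and the reagent is basic towards a β-alkoxy aldehyde that carries a lactone. The fallback sets out from 22 (with 14 as partner) and comes back at 25, using a sulfone-stabilised carbanion in place of the allylmetal. Chloride 22 and PhSO2Na in DMF give 3-[(3E)-4-methyl-5-(phenylsulfonyl)pent-3-en-1-yl]furan F5. n-BuLi in THF at −78 °C gives its α-lithio derivative F6, which adds through the sulfonyl-bearing carbon to aldehyde 14 to give the β-hydroxy sulfone F7. Dess–Martin oxidation gives the β-keto sulfone F8, and SmI2 in THF/MeOH at −78 °C removes the sulfonyl group; protonation of the enolate at the α-carbon gives 25 directly.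

**Third: step 8.** The vinyl oxirane may be opened with poor SN2′/SN2 or E/Z selectivity, which would contaminate the C7=C8 geometry. The fallback sets out from 17 and comes back at 20. The Grignard reagent 19 made from 17 is cross-coupled with prenyl chloride (Li2CuCl4 cat., THF, 0 °C), a direct coupling with no olefin geometry at stake, to give perillene F9. SeO2 (cat.)/t-BuOOH in CH2Cl2 then hydroxylates the methyl group trans to the chain, with the inherent (E)-selectivity of selenium dioxide allylic oxidation, to give 20.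

## Further compounds

F1 | step 6 | methyl (4R,5R,8E,12E)-4,5-epoxy-15-(furan-3-yl)-10-hydroxy-4,8,12-trimethylpentadeca-8,12-dienoate (both C10 epimers) | COC(=O)CC[C@@]1(C)O[C@@H]1CC/C(C)=C/C(O)C/C(C)=C/CCc1ccoc1
F2 | step 6 | methyl (4R,5R,8E,12E)-4,5-epoxy-15-(furan-3-yl)-4,8,12-trimethyl-10-oxopentadeca-8,12-dienoate | COC(=O)CC[C@@]1(C)O[C@@H]1CC/C(C)=C/C(=O)C/C(C)=C/CCc1ccoc1
F3 | step 6 | (5S)-5-[(1R,4E,8E)-11-(furan-3-yl)-1-hydroxy-4,8-dimethyl-6-oxoundeca-4,8-dien-1-yl]-5-methyldihydrofuran-2(3H)-one | C/C(=C\CCc1ccoc1)CC(=O)/C=C(C)/CC[C@H]([C@]1(C)CCC(=O)O1)O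
F4 | step 6 | (5S)-5-[(2R,5S)-5-[(4E)-7-(furan-3-yl)-4-methyl-2-oxohept-4-en-1-yl]-5-methyltetrahydrofuran-2-yl]-5-methyldihydrofuran-2(3H)-one (C12 epimer of 25) | C/C(=C\CCc1ccoc1)CC(=O)C[C@]1(C)CC[C@H]([C@]2(C)CCC(=O)O2)O1
F5 | step 10 | 3-[(3E)-4-methyl-5-(phenylsulfonyl)pent-3-en-1-yl]furan | O=S(=O)(C/C(C)=C/CCc1ccoc1)c1ccccc1
F6 | step 10 | α-lithio derivative of F5 | [Li]C(/C(C)=C/CCc1ccoc1)S(=O)(=O)c1ccccc1
F7 | step 10 | (5S)-5-[(2R,5R)-5-[(4E)-7-(furan-3-yl)-2-hydroxy-4-methyl-3-(phenylsulfonyl)hept-4-en-1-yl]-5-methyltetrahydrofuran-2-yl]-5-methyldihydrofuran-2(3H)-one (diastereomer mixture at the two new centres) | C/C(=C\CCc1ccoc1)C(S(=O)(=O)c1ccccc1)C(O)C[C@@]1(C)CC[C@H]([C@]2(C)CCC(=O)O2)O1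
F8 | step 10 | (5S)-5-[(2R,5R)-5-[(4E)-7-(furan-3-yl)-4-methyl-2-oxo-3-(phenylsulfonyl)hept-4-en-1-yl]-5-methyltetrahydrofuran-2-yl]-5-methyldihydrofuran-2(3H)-one (epimers at the sulfonyl carbon) | C/C(=C\CCc1ccoc1)C(S(=O)(=O)c1ccccc1)C(=O)C[C@@]1(C)CC[C@H]([C@]2(C)CCC(=O)O2)O1
F9 | step 8 | perillene [3-(4-methylpent-3-en-1-yl)furan] | CC(C)=CCCc1ccoc1
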